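**Plan**

- Retrosynthesis: the two galloyl esters at O5 and O7 are removed first, then ring C is opened at the aryl ether bond O1–C8a. The open chain is cut at C2–C1′ (B-ring aryl ketone) and at C3–C4 (benzylic alkylation of a glycolate).
- Enabling feature: O1 joins the benzylic carbinol carbon C2 to the aromatic carbon C8a of ring A. The pyran (ring C) can therefore be closed at the aryl–oxygen bond of an ortho-bromoaryl 1,2-diol monoether while every bond at C2 and C3 stays intact.
- Forward: A-ring benzylic bromide plus chiral glycolate enolate (C3–C4), B-ring Grignard reagent on the Weinreb amide (C2–C1′), ketone reduction, Pd-catalysed O-arylation (the only ring formed), MOM cleavage, double galloylation, global hydrogenolysis.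
- Stereochemistry: C3 (S) comes from an auxiliary-controlled Evans alkylation. C2 (R) comes from a chelation-controlled 1,2-anti reduction of the α-benzyloxy ketone. The ring closure is stereoretentive.
- Protecting groups: MOM on O5/O7 (removed selectively before galloylation); benzyl on O3, O3′, O4′ and on the galloyl units (one final hydrogenolysis).

Key step: step 11

Assumption: the five starting materials of the compound list are commercial, and the free-phenol intermediates and the target are handled under argon.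

**Route**

Step 1
Reactants: 1 2-bromo-4,6-dimethoxybenzaldehyde
Product: 2 2-bromo-4,6-dihydroxybenzaldehyde
Conditions: BBr3 (5 equiv), CH2Cl2, −78 °C → rt; H2O
Reagents that add atoms: none
Why: Boron tribromide O-demethylation of aryl methyl ethers should free both phenols, the aldehyde and the aryl bromide being inert to the Lewis acid.

Step 2
Reactants: 2 2-bromo-4,6-dihydroxybenzaldehyde
Product: 3 2-bromo-4,6-bis(methoxymethoxy)benzaldehyde
Conditions: NaH (2.4 equiv), MOMCl (2.6 equiv), DMF, 0 °C → rt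
Reagents that add atoms: chloromethyl methyl ether (MOMCl), COCCl
Why: Williamson-type O-alkylation of the bis-phenoxide (the aldehyde is not enolisable) installs MOM ethers that withstand every later basic and organometallic step and can be removed in the presence of benzyl ethers.

Step 3
Reactants: 3 2-bromo-4,6-bis(methoxymethoxy)benzaldehyde
Product: 4 [2-bromo-4,6-bis(methoxymethoxy)phenyl]methanol
Conditions: NaBH4, MeOH–THF, 0 °C
Reagents that add atoms: none
Why: Borohydride reduction of an aryl aldehyde is chemoselective and leaves the aryl bromide and the acetals untouched.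

Step 4
Reactants: 4 [2-bromo-4,6-bis(methoxymethoxy)phenyl]methanol
Product: 5 1-bromo-2-(bromomethyl)-3,5-bis(methoxymethoxy)benzene
Conditions: CBr4, PPh3, CH2Cl2, 0 °C; quick filtration through Et3N-deactivated silica, used at once
Reagents that add atoms: carbon tetrabromide, BrC(Br)(Br)Br
Why: The Appel reaction converts the benzylic alcohol into the bromide under neutral conditions that spare the acid-labile MOM ethers.

Step 5
Reactants: 6 (R)-4-benzyloxazolidin-2-one; 7 benzyloxyacetyl chloride
Product: 9 (R)-4-benzyl-3-[2-(benzyloxy)acetyl]oxazolidin-2-one, via lithium oxazolidinide 8 (not isolated)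
Conditions: n-BuLi, THF, −78 °C; then 7, −78 → 0 °C
Reagents that add atoms: n-butyllithium, [Li]CCCC (supplies only the lithium of 8)
Why: N-Acylation of the lithiated oxazolidinone with an acid chloride is the standard preparation of Evans glycolate imides.

Step 6
Reactants: 9 (R)-4-benzyl-3-[2-(benzyloxy)acetyl]oxazolidin-2-one (1.5 equiv); 5 1-bromo-2-(bromomethyl)-3,5-bis(methoxymethoxy)benzene
Product: 11 (R)-4-benzyl-3-{(2S)-2-(benzyloxy)-3-[2-bromo-4,6-bis(methoxymethoxy)phenyl]propanoyl}oxazolidin-2-one, via sodium Z-enolate 10 (not isolated)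
Conditions: NaHMDS, THF, −78 °C; then 5, −78 → −40 °C; AcOH quench
Reagents that add atoms: sodium hexamethyldisilazide, C[Si](C)(C)N([Na])[Si](C)(C)C (supplies only the sodium of 10)
Why: In this Evans asymmetric glycolate alkylation the chelated sodium Z-enolate is shielded on one face by the C4 benzyl group of the R auxiliary, so the reactive benzylic bromide should add to the opposite face and set the α-carbon (the future C3) as S.

Step 7
Reactants: 11 (R)-4-benzyl-3-{(2S)-2-(benzyloxy)-3-[2-bromo-4,6-bis(methoxymethoxy)phenyl]propanoyl}oxazolidin-2-one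
Product: 13 (2S)-2-(benzyloxy)-3-[2-bromo-4,6-bis(methoxymethoxy)phenyl]propanoic acid, via peroxy acid 12 (not isolated)
Conditions: LiOH, H2O2, THF–H2O, 0 °C; then Na2SO3; 1 M HCl to pH 3 at 0 °C
Reagents that add atoms: hydrogen peroxide, OO
Why: Lithium hydroperoxide attacks the exocyclic imide carbonyl selectively (Evans auxiliary cleavage) and the α-alkoxy stereocentre is not epimerised under these cold, weakly basic conditions.

Step 8
Reactants: 13 (2S)-2-(benzyloxy)-3-[2-bromo-4,6-bis(methoxymethoxy)phenyl]propanoic acid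
Product: 15 (2S)-2-(benzyloxy)-3-[2-bromo-4,6-bis(methoxymethoxy)phenyl]-N-methoxy-N-methylpropanamide, via acyl imidazolide 14 (not isolated)
Conditions: CDI, CH2Cl2, rt; then MeNH(OMe)·HCl, rt
Reagents that add atoms: N,O-dimethylhydroxylamine hydrochloride, CNOC.Cl; 1,1′-carbonyldiimidazole, O=C(n1ccnc1)n1ccnc1 (its imidazolyl group is present only in 14)
Why: Weinreb amide formation through the acyl imidazolide is a mild acyl substitution that an α-alkoxy acid undergoes without loss of configuration.

Step 9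
Reactants: 16 4-bromo-1,2-bis(benzyloxy)benzene (1.8 equiv); 15 (2S)-2-(benzyloxy)-3-[2-bromo-4,6-bis(methoxymethoxy)phenyl]-N-methoxy-N-methylpropanamide
Product: 18 (2S)-2-(benzyloxy)-1-[3,4-bis(benzyloxy)phenyl]-3-[2-bromo-4,6-bis(methoxymethoxy)phenyl]propan-1-one, via aryl Grignard reagent 17 (not isolated)
Conditions: Mg, I2 (cat.), THF, 40 °C → rt; then 15, THF, −10 → 0 °C; sat. NH4Cl
Reagents that add atoms: magnesium, [Mg] (present only in 17)
Why: In this Weinreb ketone synthesis the magnesium-chelated tetrahedral adduct collapses only on work-up, so a single aryl group is delivered, the α-centre is not enolised and the A-ring bromide does not exchange with an aryl Grignard reagent.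

Step 10
Reactants: 18 (2S)-2-(benzyloxy)-1-[3,4-bis(benzyloxy)phenyl]-3-[2-bromo-4,6-bis(methoxymethoxy)phenyl]propan-1-one
Product: 19 (1R,2S)-2-(benzyloxy)-1-[3,4-bis(benzyloxy)phenyl]-3-[2-bromo-4,6-bis(methoxymethoxy)phenyl]propan-1-ol
Conditions: Zn(BH4)2, Et2O–CH2Cl2, −78 → −20 °C
Reagents that add atoms: none
Why: In this chelation-controlled (Cram chelate) reduction zinc bridges the carbonyl and the α-benzyloxy oxygen, and hydride should enter from the face of the α-hydrogen, away from the arylmethyl group, giving the 1,2-anti alcohol with the new carbinol centre (the future C2) R.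

Step 11
Reactants: 19 (1R,2S)-2-(benzyloxy)-1-[3,4-bis(benzyloxy)phenyl]-3-[2-bromo-4,6-bis(methoxymethoxy)phenyl]propan-1-ol
Product: 20 (2R,3S)-3-(benzyloxy)-2-[3,4-bis(benzyloxy)phenyl]-5,7-bis(methoxymethoxy)chroman
Conditions: Pd(OAc)2 (5 mol %), rac-2-(di-tert-butylphosphino)-1,1′-binaphthyl (6 mol %), Cs2CO3 (1.5 equiv), toluene, 80 °C
Reagents that add atoms: none
Why: Pd(0) inserts into the C8a–Br bond, carbonate-assisted exchange of bromide for the C1 alkoxide gives a seven-membered aryl(alkoxo)palladium chelate, and C–O reductive elimination, accelerated by the bulky di-tert-butylbiarylphosphine, releases the chroman and Pd(0). This is the known palladium-catalysed intramolecular O-arylation (Buchwald–Hartwig-type etherification) of secondary alcohols bearing an ortho-bromoaryl tether, which gives chromans. Ring C is closed at the O1–C8a bond as a six-membered ring by reductive elimination from the oxapalladacycle, formally a 6-exo attack of oxygen on the aryl carbon. No stereocentre is created, because neither the carbinol C–O bond nor any bond at the neighbouring carbon is broken, so the 1R,2S configuration of 19 becomes 2R,3S in 20. Only chemoselectivity is needed: etherification must outrun β-hydride elimination (ketone plus debrominated arene) and a single ring size must form. This is secured by the hindered ligand with a weak base, by the carbinol being the only free hydroxyl, and by the benzyl ether on the adjacent oxygen, which excludes a dihydrobenzofuran.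

Step 12
Reactants: 20 (2R,3S)-3-(benzyloxy)-2-[3,4-bis(benzyloxy)phenyl]-5,7-bis(methoxymethoxy)chroman
Product: 21 (2R,3S)-3-(benzyloxy)-2-[3,4-bis(benzyloxy)phenyl]chroman-5,7-diol
Conditions: conc. HCl (cat.), MeOH–THF, 40 °C, argon
Reagents that add atoms: none
Why: Acid-catalysed acetal exchange with the large excess of methanol removes both MOM groups as formaldehyde dimethyl acetal, while benzyl ethers and the flavan ring are stable to dilute methanolic acid.

Step 13
Reactants: 21 (2R,3S)-3-(benzyloxy)-2-[3,4-bis(benzyloxy)phenyl]chroman-5,7-diol; 22 3,4,5-tris(benzyloxy)benzoic acid (2.4 equiv)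
Product: 23 (2R,3S)-3-(benzyloxy)-2-[3,4-bis(benzyloxy)phenyl]chroman-5,7-diyl bis[3,4,5-tris(benzyloxy)benzoate]
Conditions: DCC, DMAP, CH2Cl2, 0 °C → rt
Reagents that add atoms: none
Why: Steglich esterification acylates the two phenols, the only free hydroxyls of 21, so no site selectivity is required.

Step 14
Reactants: 23 (2R,3S)-3-(benzyloxy)-2-[3,4-bis(benzyloxy)phenyl]chroman-5,7-diyl bis[3,4,5-tris(benzyloxy)benzoate]
Product: 24 catechin 5,7-di-O-gallate, (2R,3S)-2-(3,4-dihydroxyphenyl)-3-hydroxychroman-5,7-diyl bis(3,4,5-trihydroxybenzoate)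
Conditions: H2 (1 atm), 20% Pd(OH)2/C, THF–MeOH, rt, neutral work-up under argon
Reagents that add atoms: none
Why: Catalytic hydrogenolysis should cleave all nine O-benzyl groups under neutral conditions that leave the aryl gallate esters and the chroman C–O bonds intact, as is usual for benzylated catechin gallates.

**Compound list**

1 | 2-bromo-4,6-dimethoxybenzaldehyde | COc1cc(Br)c(C=O)c(OC)c1 | starting material
2 | 2-bromo-4,6-dihydroxybenzaldehyde | O=Cc1c(O)cc(O)cc1Br | intermediate
3 | 2-bromo-4,6-bis(methoxymethoxy)benzaldehyde | COCOc1cc(Br)c(C=O)c(OCOC)c1 | intermediate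
4 | [2-bromo-4,6-bis(methoxymethoxy)phenyl]methanol | COCOc1cc(Br)c(CO)c(OCOC)c1 | intermediate
5 | 1-bromo-2-(bromomethyl)-3,5-bis(methoxymethoxy)benzene | COCOc1cc(Br)c(CBr)c(OCOC)c1 | intermediate
6 | (R)-4-benzyloxazolidin-2-one | O=C1N[C@H](Cc2ccccc2)CO1 | starting material
7 | benzyloxyacetyl chloride | O=C(Cl)COCc1ccccc1 | starting material
8 | lithium (R)-4-benzyl-2-oxooxazolidin-3-ide | [Li+].O=C1[N-][C@H](Cc2ccccc2)CO1 | intermediate (not isolated)
9 | (R)-4-benzyl-3-[2-(benzyloxy)acetyl]oxazolidin-2-one | O=C(COCc1ccccc1)N1[C@H](Cc2ccccc2)COC1=O | intermediate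
10 | sodium (Z)-enolate of 9 | [Na+].[O-]/C(=C\OCc1ccccc1)N1[C@H](Cc2ccccc2)COC1=O | intermediate (not isolated)
11 | (R)-4-benzyl-3-{(2S)-2-(benzyloxy)-3-[2-bromo-4,6-bis(methoxymethoxy)phenyl]propanoyl}oxazolidin-2-one | O=C([C@@H](OCc1ccccc1)Cc1c(Br)cc(OCOC)cc1OCOC)N1[C@H](Cc2ccccc2)COC1=O | intermediate
12 | (2S)-2-(benzyloxy)-3-[2-bromo-4,6-bis(methoxymethoxy)phenyl]propaneperoxoic acid | OOC(=O)[C@@H](OCc1ccccc1)Cc1c(Br)cc(OCOC)cc1OCOC | intermediate (not isolated)
13 | (2S)-2-(benzyloxy)-3-[2-bromo-4,6-bis(methoxymethoxy)phenyl]propanoic acid | OC(=O)[C@@H](OCc1ccccc1)Cc1c(Br)cc(OCOC)cc1OCOC | intermediate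
14 | (2S)-2-(benzyloxy)-3-[2-bromo-4,6-bis(methoxymethoxy)phenyl]-1-(1H-imidazol-1-yl)propan-1-one | O=C(n1ccnc1)[C@@H](OCc1ccccc1)Cc1c(Br)cc(OCOC)cc1OCOC | intermediate (not isolated)
15 | (2S)-2-(benzyloxy)-3-[2-bromo-4,6-bis(methoxymethoxy)phenyl]-N-methoxy-N-methylpropanamide | CON(C)C(=O)[C@@H](OCc1ccccc1)Cc1c(Br)cc(OCOC)cc1OCOC | intermediate
16 | 4-bromo-1,2-bis(benzyloxy)benzene | Brc1ccc(OCc2ccccc2)c(OCc2ccccc2)c1 | starting material
17 | [3,4-bis(benzyloxy)phenyl]magnesium bromide | Br[Mg]c1ccc(OCc2ccccc2)c(OCc2ccccc2)c1 | intermediate (not isolated)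
18 | (2S)-2-(benzyloxy)-1-[3,4-bis(benzyloxy)phenyl]-3-[2-bromo-4,6-bis(methoxymethoxy)phenyl]propan-1-one | O=C(c1ccc(OCc2ccccc2)c(OCc2ccccc2)c1)[C@@H](OCc1ccccc1)Cc1c(Br)cc(OCOC)cc1OCOC | intermediate
19 | (1R,2S)-2-(benzyloxy)-1-[3,4-bis(benzyloxy)phenyl]-3-[2-bromo-4,6-bis(methoxymethoxy)phenyl]propan-1-ol | O[C@H](c1ccc(OCc2ccccc2)c(OCc2ccccc2)c1)[C@@H](OCc1ccccc1)Cc1c(Br)cc(OCOC)cc1OCOC | intermediate
20 | (2R,3S)-3-(benzyloxy)-2-[3,4-bis(benzyloxy)phenyl]-5,7-bis(methoxymethoxy)chroman | COCOc1cc(OCOC)c2c(c1)O[C@H](c1ccc(OCc3ccccc3)c(OCc3ccccc3)c1)[C@@H](OCc1ccccc1)C2 | intermediate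
21 | (2R,3S)-3-(benzyloxy)-2-[3,4-bis(benzyloxy)phenyl]chroman-5,7-diol | Oc1cc(O)c2c(c1)O[C@H](c1ccc(OCc3ccccc3)c(OCc3ccccc3)c1)[C@@H](OCc1ccccc1)C2 | intermediate
22 | 3,4,5-tris(benzyloxy)benzoic acid | OC(=O)c1cc(OCc2ccccc2)c(OCc2ccccc2)c(OCc2ccccc2)c1 | starting material
23 | (2R,3S)-3-(benzyloxy)-2-[3,4-bis(benzyloxy)phenyl]chroman-5,7-diyl bis[3,4,5-tris(benzyloxy)benzoate] | O=C(Oc1cc(OC(=O)c2cc(OCc3ccccc3)c(OCc3ccccc3)c(OCc3ccccc3)c2)c2c(c1)O[C@H](c1ccc(OCc3ccccc3)c(OCc3ccccc3)c1)[C@@H](OCc1ccccc1)C2)c1cc(OCc2ccccc2)c(OCc2ccccc2)c(OCc2ccccc2)c1 | intermediate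
24 | catechin 5,7-di-O-gallate, (2R,3S)-2-(3,4-dihydroxyphenyl)-3-hydroxychroman-5,7-diyl bis(3,4,5-trihydroxybenzoate) | O=C(Oc1cc(OC(=O)c2cc(O)c(O)c(O)c2)c2c(c1)O[C@H](c1ccc(O)c(O)c1)[C@@H](O)C2)c1cc(O)c(O)c(O)c1 | target

**Step count and risks**

Total steps: 14. Longest linear sequence: 13 steps (steps 1–4 and 6–14, from 1 to 24); step 5 is the only side-branch operation.

Steps most likely to fail:

1. Step 11. β-Hydride elimination from the palladium alkoxide (oxidation of the benzylic carbinol with loss of the bromide) may outrun C–O reductive elimination at the electron-rich aryl group. The fallback sets out from 19 and comes back at 21. Miyaura borylation of the C–Br bond (B2pin2, Pd(dppf)Cl2, KOAc, dioxane, 80 °C) should give the arylboronic ester (1R,2S)-2-(benzyloxy)-1-[3,4-bis(benzyloxy)phenyl]-3-[2,4-bis(methoxymethoxy)-6-(4,4,5,5-tetramethyl-1,3,2-dioxaborolan-2-yl)phenyl]propan-1-ol F1. Oxidation (NaBO3·4H2O, THF–H2O, rt) should then give the phenol (1R,2S)-2-(benzyloxy)-1-[3,4-bis(benzyloxy)phenyl]-3-[2-hydroxy-4,6-bis(methoxymethoxy)phenyl]propan-1-ol F2. Methanolic HCl should then cleave both MOM ethers and ionise the benzylic alcohol to the 4-benzyloxy-stabilised cation. One of the two now equivalent ortho-phenols captures this cation (classical flavan-3-ol cyclodehydration, O1–C2 bond formation). C2 is then set under control of C3, the 2,3-trans isomer being the expected major product, which is 21.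

2. Step 6. The electron-rich benzylic bromide may ionise and self-condense, and the glycolate enolate may decompose before the hindered SN2 alkylation takes place. The fallback sets out from 3 and comes back at 13; steps 3–7 are then not needed. Horner–Wadsworth–Emmons olefination of 3 with methyl 2-(benzyloxy)-2-(dimethoxyphosphoryl)acetate (NaH, THF, 0 °C → rt) should give methyl (Z)-2-(benzyloxy)-3-[2-bromo-4,6-bis(methoxymethoxy)phenyl]prop-2-enoate F3. Saponification (LiOH, THF–H2O) should give (Z)-2-(benzyloxy)-3-[2-bromo-4,6-bis(methoxymethoxy)phenyl]prop-2-enoic acid F4. Homogeneous asymmetric hydrogenation of this α-alkoxyacrylic acid (chiral iridium spiro-phosphine-oxazoline or Ru–BINAP carboxylate catalyst, H2, MeOH, Et3N) should then give 13. The ligand antipode is chosen by screening to deliver the S acid, and the aryl bromide is expected to survive.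

3. Step 12. Formaldehyde equivalents released during acid cleavage may C-alkylate the highly nucleophilic 5,7-dihydroxy ring, and the acid may ionise the benzylic C2–O1 bond. The fallback sets out from 20 and comes back at 21. Treatment with TESOTf and 2,2′-bipyridyl (CH2Cl2, 0 °C → rt) should exchange the aryl MOM ethers for silyl ethers without free acid, the methoxymethyl group being carried off on the pyridine nitrogen. This should give (2R,3S)-3-(benzyloxy)-2-[3,4-bis(benzyloxy)phenyl]-5,7-bis(triethylsilyloxy)chroman F5. Acetic-acid-buffered TBAF (THF, 0 °C) should then desilylate it to 21.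

Further compounds
F1 | step 11 | (1R,2S)-2-(benzyloxy)-1-[3,4-bis(benzyloxy)phenyl]-3-[2,4-bis(methoxymethoxy)-6-(4,4,5,5-tetramethyl-1,3,2-dioxaborolan-2-yl)phenyl]propan-1-ol | O[C@H](c1ccc(OCc2ccccc2)c(OCc2ccccc2)c1)[C@@H](OCc1ccccc1)Cc1c(B2OC(C)(C)C(C)(C)O2)cc(OCOC)cc1OCOC
F2 | step 11 | (1R,2S)-2-(benzyloxy)-1-[3,4-bis(benzyloxy)phenyl]-3-[2-hydroxy-4,6-bis(methoxymethoxy)phenyl]propan-1-ol | O[C@H](c1ccc(OCc2ccccc2)c(OCc2ccccc2)c1)[C@@H](OCc1ccccc1)Cc1c(O)cc(OCOC)cc1OCOC
F3 | step 6 | methyl (Z)-2-(benzyloxy)-3-[2-bromo-4,6-bis(methoxymethoxy)phenyl]prop-2-enoate | COC(=O)/C(OCc1ccccc1)=C/c1c(Br)cc(OCOC)cc1OCOC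
F4 | step 6 | (Z)-2-(benzyloxy)-3-[2-bromo-4,6-bis(methoxymethoxy)phenyl]prop-2-enoic acid | OC(=O)/C(OCc1ccccc1)=C/c1c(Br)cc(OCOC)cc1OCOC
F5 | step 12 | (2R,3S)-3-(benzyloxy)-2-[3,4-bis(benzyloxy)phenyl]-5,7-bis(triethylsilyloxy)chroman | CC[Si](CC)(CC)Oc1cc(O[Si](CC)(CC)CC)c2c(c1)O[C@H](c1ccc(OCc3ccccc3)c(OCc3ccccc3)c1)[C@@H](OCc1ccccc1)C2
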